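The numbers in the tables stem from a simulated flask on assumed constants; the scatter is artificial.

Start with the easy step: count the partner.

the same everywhere: starting material 5.0 × 10⁻⁴ M; catalyst 10 µM
- Tuesday's: partner 0.50 mM; second substrate 1.5 mM (fed, over 12 s); run made earlier
- flask: partner 0.500 mM; second substrate 1.00 mM (fed, over 12 s); time 6.0 min

Tuesday's run (percent of the starting material charged)

| time / s | target / % | starting material / % |
|---|---|---|
| 10.0 | 52.9 | 47.5 |
| 12.0 | 53.9 | 44.2 |
| 20.0 | 57.9 | 42.1 |
| 25.0 | 58.7 | 41.0 |
| 30.0 | 58.9 | 41.0 |
| 40.0 | 58.7 | 40.7 |

(standard deviation of a reading: 0.5 percentage points)

- steps that have been proposed: target -> over-reaction product; starting material + partner + catalyst -> catalyst + target; second substrate + partner + catalyst -> catalyst + second product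

1. time, not beyond 6.0 min, at which the flask holds most target
2. the amount of target, in percent of the starting material charged, at that time

Follow Tuesday's run slowly. With the feed still running, Tuesday's target already reads 52.9% at 10.0 s. At the end of the feed, 12.0 s, the whole charge of second substrate has entered and competes for the same partner and catalyst, and Tuesday's target reads 53.9%. From 25.0 s Tuesday's target reads flat, with 41.0% starting material still present. Take partner as Tuesday's limiting reagent, since its charge is smaller than the two substrates together. Book the partner that target did not take on Tuesday, 0.206 mM, as second product.

Measure progress by the depth u, the natural logarithm of starting material charged over starting material left; Tuesday's plateau gives u = 0.892. Second product per unit of u follows the second substrate present. So divide Tuesday's second product by its second substrate charge and by u, which gives w = 0.154, the competition number, an average over the feed read from scattered readings. Carry w to the flask, whose feed time is the same.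

Reckoned at Tuesday's depth, the flask leaves 0.0680 mM of partner unused, and each unit of u there costs 0.359 mM. My reckoning therefore puts the flask's final depth at 1.08, with 33.9% starting material left and an estimated 66.1% target. I expect the flask's peak a little after the 25.0 s at which Tuesday's target begins to read flat.

The forecast gives 0.8 min (0.5 min to 6 min) and 64% (61% to 66.5%): “Target should peak once the partner is gone”.

The flask gives 63.6% target at 0.623 min.

    target → over-reaction product (k = 4.00 × 10⁻⁴ s⁻¹)
    starting material + partner + catalyst → catalyst + target (k = 2.80 × 10⁷ M⁻² s⁻¹)
    second substrate + partner + catalyst → catalyst + second product (k = 1.10 × 10⁷ M⁻² s⁻¹)

Check w on this flask: its 35.4% starting material at 6.00 min gives 0.160 mM of second product by w, against 0.177 mM in the flask, and my reckoned 33.9% left stands against that 35.4%. Now raise the starting material to 0.0013 M. Take a first depth as partner over starting material, 0.385, subtract w's share of second product from the partner, and the reckoning leaves 66.1% of the starting material in that neighbouring flask. That neighbouring flask ends with 64.8% starting material and 0% partner left, and holds 30.5% target at 6.00 min.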